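**Assumption:** the SMILES is read literally. In labdane numbering (C1–C10 decalin, C11–C15 side chain, C17 = methyl on C8, C20 = methyl on C10) it is 5S,8R,9R,10R,13S, so the decalin is cis-fused (C20 and H-5 on the same face). Compounds 1, 3 and 12 and all reagents are commercial and achiral.

**Retrosynthetic overview**
1. Target ← primary-selective acetylation of the 8,15-diol; equatorial 8-OH and axial 8-CH3 ← hydride opening of the 8,17-epoxide ← convex-face epoxidation of a C8 exocyclic methylene ← C8 ketone.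
2. C9–C11 bond ← Mukaiyama aldol of the C8/C9 silyl enol ether of the cis-decalone with a C11–C15 aldehyde, then dehydration and convex-face hydrogenation (sets C9).
3. Side-chain aldehyde (C13) ← pig liver esterase (a carboxylesterase) desymmetrisation of dimethyl 3-methylglutarate.
4. Quaternary C10 and the cis fusion ← Me2CuLi addition to the bicyclic C9=C10 enone from the H-5 face; ring A ← ring-closing metathesis (C2=C3) of a 3-allyl-4-(1,1-dimethylallyl)cyclohexenone.
5. Ring B is made first (organocatalytic Michael addition of 3,3-dimethylpent-4-enal to methyl vinyl ketone sets C5, then aldol condensation); ring A second.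

**Route**

Step 1
Reactants: 1 methyl 3,3-dimethylpent-4-enoate
Product: 2 3,3-dimethylpent-4-enal
Conditions: i-Bu2AlH (1.05 equiv), CH2Cl2, −78 °C; Rochelle salt work-up
Reagents that add atoms: none
Why: Partial ester reduction with i-Bu2AlH stops at the aluminium hemiacetal at −78 °C and gives the aldehyde on work-up; no stereocenter is involved.

Step 2
Reactants: 2 3,3-dimethylpent-4-enal; 3 but-3-en-2-one
Product: 4 (2S)-2-(2-methylbut-3-en-2-yl)-5-oxohexanal
Conditions: (S)-2-[diphenyl(trimethylsilyloxy)methyl]pyrrolidine (10 mol%), ethyl 3,4-dihydroxybenzoate (20 mol%), 3 (1.5 equiv), neat, 4 °C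
Reagents that add atoms: none
Why: Enamine-catalysed asymmetric Michael addition: the E-enamine of 2 attacks the enone from the face away from the diarylsilyloxymethyl group, setting C5 (S) as the first stereocenter.

Step 3
Reactants: 4 (2S)-2-(2-methylbut-3-en-2-yl)-5-oxohexanal
Product: 6 (4R)-4-(2-methylbut-3-en-2-yl)cyclohex-2-en-1-one, via aldol ketol 5 (not isolated)
Conditions: LiOH (0.3 equiv), i-PrOH, rt
Reagents that add atoms: none
Why: Intramolecular aldol condensation of the methyl ketone onto the aldehyde closes ring B; the hindered C5–H is not enolised under this mild base (the descriptor changes to R only through CIP priorities).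

Step 4
Reactants: 6 (4R)-4-(2-methylbut-3-en-2-yl)cyclohex-2-en-1-one
Product: 7 trimethyl{[(3S,4R)-4-(2-methylbut-3-en-2-yl)-3-(prop-2-en-1-yl)cyclohex-1-en-1-yl]oxy}silane
Conditions: allylMgBr, CuBr·SMe2, LiCl, TMSCl, THF, −78 °C; Et3N quench
Reagents that add atoms: allylmagnesium bromide, C=CC[Mg]Br; chlorotrimethylsilane, C[Si](C)(C)Cl
Why: TMSCl-accelerated allylcopper conjugate addition occurs anti to the bulky C5 substituent and traps the regiodefined C8–C9 enolate as its silyl enol ether; the new C10 center is temporary.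

Step 5
Reactants: 7 the silyl enol ether above
Product: 8 (4S)-4-(2-methylbut-3-en-2-yl)-3-(prop-2-en-1-yl)cyclohex-2-en-1-one
Conditions: Pd(OAc)2 (1.1 equiv), MeCN, rt
Reagents that add atoms: none
Why: Saegusa–Ito oxidation: divalent palladium binds C9 and β-hydride elimination of H-10 regenerates the enone regiospecifically, now carrying the allyl group on C10; C5 is untouched.

Step 6
Reactants: 8 the 3-allyl enone above
Product: 9 (4aS)-5,5-dimethyl-4,4a,5,8-tetrahydronaphthalen-2(3H)-one
Conditions: second-generation Grubbs catalyst RuCl2(=CHPh)(PCy3)(SIMes) (3 mol%), CH2Cl2, 40 °C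
Reagents that add atoms: none
Why: Ring-closing metathesis of the allyl and vinyl groups forms ring A (C2=C3) with loss of ethene, while the trisubstituted enone is inert.

Step 7
Reactants: 9 the bicyclic dienone above
Product: 10 (4aS)-5,5-dimethyl-4,4a,5,6,7,8-hexahydronaphthalen-2(3H)-one
Conditions: H2 (1 atm), RhCl(PPh3)3 (5 mol%), toluene, rt
Reagents that add atoms: none
Why: Homogeneous hydrogenation with RhCl(PPh3)3 saturates the cis-disubstituted C2=C3 alkene much faster than the conjugated trisubstituted enone.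

Step 8
Reactants: 10 the bicyclic enone above
Product: 11 trimethyl{[(4aS,8aR)-5,5,8a-trimethyl-3,4,4a,5,6,7,8,8a-octahydronaphthalen-2-yl]oxy}silane
Conditions: Me2CuLi (from MeLi and CuI), TMSCl, Et2O, −78 to −20 °C; Et3N quench
Reagents that add atoms: methyllithium (used as lithium dimethylcuprate), C[Li]; chlorotrimethylsilane, C[Si](C)(C)Cl
Why: Gilman cuprate conjugate addition delivers methyl to C10 from the H-5 face (axial on ring B, away from the axial C4 methyl), which is the known cis-selective outcome for such octalones; this sets C10 (R) and gives a regiodefined C8–C9 enol ether.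

Step 9
Reactants: 12 dimethyl 3-methylpentanedioate
Product: 13 (3R)-5-methoxy-3-methyl-5-oxopentanoic acid
Conditions: pig liver esterase (a carboxylesterase), phosphate buffer pH 7 with 20% MeOH, −10 °C, pH-stat with 1 M NaOH; then HCl to pH 2
Reagents that add atoms: water, O
Why: Enzymatic desymmetrisation: the esterase hydrolyses one enantiotopic ester group of the prochiral diester (reported up to about 97% ee under these conditions), creating the future C13.

Step 10
Reactants: 13 (3R)-5-methoxy-3-methyl-5-oxopentanoic acid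
Product: 14 methyl (3R)-5-hydroxy-3-methylpentanoate
Conditions: BH3·SMe2, THF, 0 °C to rt
Reagents that add atoms: none
Why: Chemoselective borane reduction of the carboxylic acid in the presence of the ester makes the acid terminus the future C15; the stereocenter is not touched.

Step 11
Reactants: 14 methyl (3R)-5-hydroxy-3-methylpentanoate
Product: 15 methyl (3R)-5-[(tert-butyldimethylsilyl)oxy]-3-methylpentanoate
Conditions: TBSCl, imidazole, DMF, rt
Reagents that add atoms: tert-butyl(chloro)dimethylsilane, CC(C)(C)[Si](C)(C)Cl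
Why: Silyl ether protection of the primary alcohol prevents lactonisation and survives all later steps up to fluoride cleavage.

Step 12
Reactants: 15 the silyl ether ester above
Product: 16 (3R)-5-[(tert-butyldimethylsilyl)oxy]-3-methylpentanal
Conditions: i-Bu2AlH (1.05 equiv), CH2Cl2, −78 °C; Rochelle salt work-up
Reagents that add atoms: none
Why: Partial ester reduction with i-Bu2AlH gives the C11 aldehyde; the β-stereocenter cannot epimerise.

Step 13
Reactants: 11 the silyl enol ether from step 8; 16 the aldehyde from step 12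
Product: 17 (4aS,8aR)-1-{(3R)-5-[(tert-butyldimethylsilyl)oxy]-1-hydroxy-3-methylpentyl}-5,5,8a-trimethyloctahydronaphthalen-2(1H)-one (mixture at C9 and C11)
Conditions: TiCl4 (1.1 equiv), CH2Cl2, −78 °C; aqueous NaHCO3
Reagents that add atoms: none
Why: Mukaiyama aldol addition forms the C9–C11 bond only at the enol-ether carbon; the two new centers are removed or reset in steps 14 and 15.

Step 14
Reactants: 17 the aldol adduct above
Product: 19 (4aS,8aR)-1-{(3S)-5-[(tert-butyldimethylsilyl)oxy]-3-methylpentylidene}-5,5,8a-trimethyloctahydronaphthalen-2(1H)-one (E/Z mixture), via C11 mesylate 18 (not isolated)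
Conditions: MsCl, Et3N, CH2Cl2, 0 °C; then DBU, rt
Reagents that add atoms: none
Why: Mesylation followed by E1cB elimination gives the exocyclic enone; both alkene isomers converge in step 15.

Step 15
Reactants: 19 the exocyclic enone above
Product: 20 (1R,4aS,8aR)-1-{(3S)-5-[(tert-butyldimethylsilyl)oxy]-3-methylpentyl}-5,5,8a-trimethyloctahydronaphthalen-2(1H)-one
Conditions: H2 (1 atm), 10% Pd/C, EtOAc, rt; then NaOMe (0.2 equiv), MeOH, rt
Reagents that add atoms: none
Why: Heterogeneous hydrogenation adds H-9 from the convex face (opposite the axial C1 of ring A), and the base equilibration confirms this as the thermodynamic epimer with the side chain equatorial, setting C9 (R).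

Step 16
Reactants: 20 the ketone above
Product: 21 tert-butyldimethyl({(3S)-3-methyl-5-[(1S,4aS,8aR)-5,5,8a-trimethyl-2-methylidenedecahydronaphthalen-1-yl]pentyl}oxy)silane
Conditions: Ph3PCH3Br, KOtBu, toluene, 80 °C
Reagents that add atoms: methyltriphenylphosphonium bromide, C[P+](c1ccccc1)(c1ccccc1)c1ccccc1.[Br-]
Why: Wittig methylenation of the hindered ketone installs C17; C9 is already in its stable configuration (its descriptor changes to S only through CIP priorities).

Step 17
Reactants: 21 the exocyclic alkene above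
Product: 22 tert-butyldimethyl({(3S)-3-methyl-5-[(1'R,2R,4a'S,8a'R)-5',5',8a'-trimethyloctahydro-1'H-spiro[oxirane-2,2'-naphthalen]-1'-yl]pentyl}oxy)silane (8,17-epoxide, oxygen on the face of the C10 methyl)
Conditions: mCPBA, NaHCO3, CH2Cl2, 0 °C
Reagents that add atoms: 3-chloroperoxybenzoic acid, OOC(=O)c1cccc(Cl)c1
Why: Prilezhaev epoxidation takes place from the convex face in the equatorial direction, because the axial direction is blocked by the syn-axial C1; this places the C8–O bond equatorial and C17 axial, setting C8 (minor epimer removed by chromatography).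

Step 18
Reactants: 22 the epoxide above
Product: 23 (1R,2R,4aS,8aR)-1-{(3S)-5-[(tert-butyldimethylsilyl)oxy]-3-methylpentyl}-2,5,5,8a-tetramethyldecahydronaphthalen-2-ol
Conditions: LiAlH4, THF, 0 °C to reflux
Reagents that add atoms: none
Why: Hydride opens the epoxide by SN2 attack at the primary C17, turning it into the axial methyl and leaving the C8–O bond, and hence C8 (R), unchanged.

Step 19
Reactants: 23 the tertiary alcohol silyl ether above
Product: 24 (1R,2R,4aS,8aR)-1-[(3S)-5-hydroxy-3-methylpentyl]-2,5,5,8a-tetramethyldecahydronaphthalen-2-ol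
Conditions: Bu4NF, THF, rt
Reagents that add atoms: none
Why: Fluoride-mediated desilylation frees the primary C15 alcohol without affecting any stereocenter.

Step 20
Reactants: 24 the diol above
Product: 25 (3S)-5-[(1R,2R,4aS,8aR)-2-hydroxy-2,5,5,8a-tetramethyldecahydronaphthalen-1-yl]-3-methylpentyl acetate
Conditions: Ac2O, pyridine, 0 °C to rt
Reagents that add atoms: acetic anhydride, CC(=O)OC(C)=O
Why: Acetylation without DMAP esterifies only the primary alcohol, since the hindered tertiary C8 alcohol does not react, and gives the target.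

**Compound list**
1 | methyl 3,3-dimethylpent-4-enoate | COC(=O)CC(C)(C)C=C | starting material
2 | 3,3-dimethylpent-4-enal | O=CCC(C)(C)C=C | intermediate
3 | but-3-en-2-one | CC(=O)C=C | starting material
4 | (2S)-2-(2-methylbut-3-en-2-yl)-5-oxohexanal | C=CC(C)(C)[C@@H](C=O)CCC(C)=O | intermediate
5 | (4S)-3-hydroxy-4-(2-methylbut-3-en-2-yl)cyclohexan-1-one (C3 epimers) | C=CC(C)(C)[C@@H]1CCC(=O)CC1O | intermediate (not isolated)
6 | (4R)-4-(2-methylbut-3-en-2-yl)cyclohex-2-en-1-one | C=CC(C)(C)[C@H]1C=CC(=O)CC1 | intermediate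
7 | trimethyl{[(3S,4R)-4-(2-methylbut-3-en-2-yl)-3-(prop-2-en-1-yl)cyclohex-1-en-1-yl]oxy}silane | C=CC(C)(C)[C@@H]1CCC(O[Si](C)(C)C)=C[C@H]1CC=C | intermediate
8 | (4S)-4-(2-methylbut-3-en-2-yl)-3-(prop-2-en-1-yl)cyclohex-2-en-1-one | C=CCC1=CC(=O)CC[C@H]1C(C)(C)C=C | intermediate
9 | (4aS)-5,5-dimethyl-4,4a,5,8-tetrahydronaphthalen-2(3H)-one | O=C1C=C2CC=CC(C)(C)[C@@H]2CC1 | intermediate
10 | (4aS)-5,5-dimethyl-4,4a,5,6,7,8-hexahydronaphthalen-2(3H)-one | O=C1C=C2CCCC(C)(C)[C@@H]2CC1 | intermediate
11 | trimethyl{[(4aS,8aR)-5,5,8a-trimethyl-3,4,4a,5,6,7,8,8a-octahydronaphthalen-2-yl]oxy}silane | C[Si](C)(C)OC1=C[C@]2(C)CCCC(C)(C)[C@@H]2CC1 | intermediate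
12 | dimethyl 3-methylpentanedioate | COC(=O)CC(C)CC(=O)OC | starting material
13 | (3R)-5-methoxy-3-methyl-5-oxopentanoic acid | COC(=O)C[C@H](C)CC(=O)O | intermediate
14 | methyl (3R)-5-hydroxy-3-methylpentanoate | COC(=O)C[C@H](C)CCO | intermediate
15 | methyl (3R)-5-[(tert-butyldimethylsilyl)oxy]-3-methylpentanoate | COC(=O)C[C@H](C)CCO[Si](C)(C)C(C)(C)C | intermediate
16 | (3R)-5-[(tert-butyldimethylsilyl)oxy]-3-methylpentanal | O=CC[C@H](C)CCO[Si](C)(C)C(C)(C)C | intermediate
17 | (4aS,8aR)-1-{(3R)-5-[(tert-butyldimethylsilyl)oxy]-1-hydroxy-3-methylpentyl}-5,5,8a-trimethyloctahydronaphthalen-2(1H)-one (mixture at C9 and C11) | CC(C)(C)[Si](C)(C)OCC[C@@H](C)CC(O)C1[C@]2(C)CCCC(C)(C)[C@@H]2CCC1=O | intermediate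
18 | (3R)-5-[(tert-butyldimethylsilyl)oxy]-3-methyl-1-[(4aS,8aR)-5,5,8a-trimethyl-2-oxodecahydronaphthalen-1-yl]pentyl methanesulfonate (mixture at C9 and C11) | CC(C)(C)[Si](C)(C)OCC[C@@H](C)CC(OS(C)(=O)=O)C1[C@]2(C)CCCC(C)(C)[C@@H]2CCC1=O | intermediate (not isolated)
19 | (4aS,8aR)-1-{(3S)-5-[(tert-butyldimethylsilyl)oxy]-3-methylpentylidene}-5,5,8a-trimethyloctahydronaphthalen-2(1H)-one (E/Z mixture) | CC(C)(C)[Si](C)(C)OCC[C@@H](C)CC=C1[C@]2(C)CCCC(C)(C)[C@@H]2CCC1=O | intermediate
20 | (1R,4aS,8aR)-1-{(3S)-5-[(tert-butyldimethylsilyl)oxy]-3-methylpentyl}-5,5,8a-trimethyloctahydronaphthalen-2(1H)-one | CC(C)(C)[Si](C)(C)OCC[C@@H](C)CC[C@@H]1[C@]2(C)CCCC(C)(C)[C@@H]2CCC1=O | intermediate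
21 | tert-butyldimethyl({(3S)-3-methyl-5-[(1S,4aS,8aR)-5,5,8a-trimethyl-2-methylidenedecahydronaphthalen-1-yl]pentyl}oxy)silane | CC(C)(C)[Si](C)(C)OCC[C@@H](C)CC[C@@H]1[C@]2(C)CCCC(C)(C)[C@@H]2CCC1=C | intermediate
22 | tert-butyldimethyl({(3S)-3-methyl-5-[(1'R,2R,4a'S,8a'R)-5',5',8a'-trimethyloctahydro-1'H-spiro[oxirane-2,2'-naphthalen]-1'-yl]pentyl}oxy)silane | CC(C)(C)[Si](C)(C)OCC[C@@H](C)CC[C@@H]1[C@]2(C)CCCC(C)(C)[C@@H]2CC[C@]13CO3 | intermediate
23 | (1R,2R,4aS,8aR)-1-{(3S)-5-[(tert-butyldimethylsilyl)oxy]-3-methylpentyl}-2,5,5,8a-tetramethyldecahydronaphthalen-2-ol | CC(C)(C)[Si](C)(C)OCC[C@@H](C)CC[C@@H]1[C@]2(C)CCCC(C)(C)[C@@H]2CC[C@@]1(C)O | intermediate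
24 | (1R,2R,4aS,8aR)-1-[(3S)-5-hydroxy-3-methylpentyl]-2,5,5,8a-tetramethyldecahydronaphthalen-2-ol | OCC[C@@H](C)CC[C@@H]1[C@]2(C)CCCC(C)(C)[C@@H]2CC[C@@]1(C)O | intermediate
25 | (3S)-5-[(1R,2R,4aS,8aR)-2-hydroxy-2,5,5,8a-tetramethyldecahydronaphthalen-1-yl]-3-methylpentyl acetate | CC(=O)OCC[C@@H](C)CC[C@@H]1[C@]2(C)CCCC(C)(C)[C@@H]2CC[C@@]1(C)O | target

**Step count:** 20 steps in total. The longest linear sequence is 16 steps (1 to 25 through steps 1–8 and 13–20); the side-chain branch (steps 9–12) is 4 steps.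

**Three steps most likely to fail, with fallbacks**

Step 2 (enamine Michael addition of a neopentyl-type aldehyde; slow turnover or insufficient ee). The fallback sets C5 by enantioselective protonation instead of C–C bond formation. It sets out from 2 (with 3): pyrrolidine-mediated Stork enamine Michael addition and KOH aldol condensation give racemic 4-(2-methylbut-3-en-2-yl)cyclohex-2-en-1-one F1. Thermodynamic dienolate formation (KOtBu, t-BuOH) and kinetic α-protonation with aqueous AcOH deconjugate it to achiral 4-(2-methylbut-3-en-2-yl)cyclohex-3-en-1-one F2. A cinchona-derived primary amine with a carboxylic acid co-catalyst then isomerises F2 through its dienamine with face-selective γ-protonation, and the route is rejoined at 6.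

Step 8 (cuprate addition to the hindered bicyclic enone; sluggish addition or eroded cis selectivity). The fallback adds the methyl group before ring A exists. It sets out from 8: Me2CuLi with TMSCl adds methyl anti to the pseudo-axial C5 substituent (the usual trans-3,4 outcome) to give trimethyl{[(3R,4S)-3-methyl-4-(2-methylbut-3-en-2-yl)-3-(prop-2-en-1-yl)cyclohex-1-en-1-yl]oxy}silane F3. Ring-closing metathesis with the second-generation Grubbs catalyst then gives trimethyl{[(4aS,8aR)-5,5,8a-trimethyl-3,4,4a,5,8,8a-hexahydronaphthalen-2-yl]oxy}silane F4, in which the cis fusion is enforced because the allyl and dimethylallyl groups are cis. Hydrogenation with RhCl(PPh3)3 saturates only the ring A alkene, and the route is rejoined at 11.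

Step 17 (facial selectivity of the peracid epoxidation). The fallback uses the more sterically demanding osmylation and makes the epoxide by ring closure. It sets out from 21: OsO4 (catalytic) with N-methylmorpholine N-oxide dihydroxylates from the convex face to (1R,2R,4aS,8aR)-1-{(3S)-5-[(tert-butyldimethylsilyl)oxy]-3-methylpentyl}-2-(hydroxymethyl)-5,5,8a-trimethyldecahydronaphthalen-2-ol F5. TsCl in pyridine sulfonylates only the primary hydroxyl to give [(1R,2R,4aS,8aR)-1-{(3S)-5-[(tert-butyldimethylsilyl)oxy]-3-methylpentyl}-2-hydroxy-5,5,8a-trimethyldecahydronaphthalen-2-yl]methyl 4-methylbenzenesulfonate F6. K2CO3 in MeOH closes F6 to the epoxide with retention at C8, and the route is rejoined at 22.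

**Further compounds**
F1 | step 2 | racemic 4-(2-methylbut-3-en-2-yl)cyclohex-2-en-1-one | C=CC(C)(C)C1C=CC(=O)CC1
F2 | step 2 | 4-(2-methylbut-3-en-2-yl)cyclohex-3-en-1-one | C=CC(C)(C)C1=CCC(=O)CC1
F3 | step 8 | trimethyl{[(3R,4S)-3-methyl-4-(2-methylbut-3-en-2-yl)-3-(prop-2-en-1-yl)cyclohex-1-en-1-yl]oxy}silane | C=CC[C@@]1(C)C=C(O[Si](C)(C)C)CC[C@H]1C(C)(C)C=C
F4 | step 8 | trimethyl{[(4aS,8aR)-5,5,8a-trimethyl-3,4,4a,5,8,8a-hexahydronaphthalen-2-yl]oxy}silane | C[Si](C)(C)OC1=C[C@]2(C)CC=CC(C)(C)[C@@H]2CC1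
F5 | step 17 | (1R,2R,4aS,8aR)-1-{(3S)-5-[(tert-butyldimethylsilyl)oxy]-3-methylpentyl}-2-(hydroxymethyl)-5,5,8a-trimethyldecahydronaphthalen-2-ol | CC(C)(C)[Si](C)(C)OCC[C@@H](C)CC[C@@H]1[C@]2(C)CCCC(C)(C)[C@@H]2CC[C@@]1(CO)O
F6 | step 17 | [(1R,2R,4aS,8aR)-1-{(3S)-5-[(tert-butyldimethylsilyl)oxy]-3-methylpentyl}-2-hydroxy-5,5,8a-trimethyldecahydronaphthalen-2-yl]methyl 4-methylbenzenesulfonate | CC(C)(C)[Si](C)(C)OCC[C@@H](C)CC[C@@H]1[C@]2(C)CCCC(C)(C)[C@@H]2CC[C@@]1(COS(=O)(=O)c3ccc(C)cc3)O
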